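I decided to count coupling partner, not substrate. The north-west run slowed sharply and still held half of its substrate at 10.0 h, and I wanted to know what had been paid for it.

all flasks: substrate 0.020 M; initiator 1.8 mM

|  | coupling partner | protic impurity | remark | time |
|---|---|---|---|---|
| north-west | 0.022 M | 6 mM | run made earlier |  |
| winter | 0.0180 M | 6.00 mM |  | 10 h |
| autumn | 0.0230 M | 6.00 mM |  | 10 h |
| noon | 0.0300 M | 6.00 mM |  | 10 h |

north-west run (percent of the substrate charged)

| time / h | substrate / % | target / % |
|---|---|---|
| 0.833 | 79 | 22 |
| 1.50 | 64 | 34 |
| 3.00 | 58 | 44 |
| 5.00 | 53 | 44 |
| 10.0 | 49 | 48 |

(readings scatter by 1.5 percentage points)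

- a species is counted by the substrate in it: one ended chains A counts as two
- amounts and yields of by-product count idle adduct too
- steps that have been proposed: coupling partner + protic impurity -> quenched reagent; coupling partner + first chain carrier <-> target + second chain carrier; substrate + second chain carrier -> by-product + first chain carrier; 2 second chain carrier -> ended chains B; 2 first chain carrier -> ended chains A; coupling partner -> decomposition product; coupling partner + by-product <-> idle adduct; initiator -> 2 initiating radical; substrate + initiating radical -> capped initiator + first chain carrier

* part of the substrate that has reacted at the end, winter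
* part of the substrate that has reacted at the end, autumn
* part of the substrate that has reacted at the end, noon
* what raising the concentration of coupling partner from its lowest to its highest value here does to the part of the substrate that has reacted (changes below 5 percentage points count as none) (no change / it rises / it falls)

My rule of thumb took coupling partner as the limiting reagent and let each protic impurity destroy one partner. North-west then had 16.0 mM of usable partner and had converted 10.2 mM of substrate by 10.0 h. That gave 1.57 for the partner cost, the usable partner spent per substrate reacted by that time. It is a reading, with a scatter of 1.5 percentage points on the substrate.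

Dividing each flask's usable partner by this cost and by its substrate gave me 38.2 % for winter, 54.2 % for autumn and 76.5 % for noon. This ratio also marks the border of the rule. In my reckoning, a ratio of 100 % marks where substrate takes over as the limiting reagent, and noon stood nearest to that, at 76.5 %.

Then I compared rates. North-west lost substrate 31.5 times faster up to 0.833 h than between 5.00 h and 10.0 h. But that late drop was 4 points, so the ratio was rough, and I could not say the run had stopped. My cost therefore belonged to 10 h.

The forecast gave 38 % (30 % to 45 %), 54 % (49 % to 60 %) and 72 % (57 % to 90 %), with the trend: it rises. Its noon value lay below mine, on the ground “perhaps slightly less if initiator death begins to limit it”.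

Winter gave 41.3 %, autumn 53.1 % and noon 69.9 %, and the trend was: it rises, by 29 points.

    coupling partner + protic impurity → quenched reagent (k = 200 M⁻¹ h⁻¹)
    coupling partner + first chain carrier ⇌ target + second chain carrier (K = 2.80, k = 2.00 × 10⁷ M⁻¹ h⁻¹)
    substrate + second chain carrier → by-product + first chain carrier (k = 2.80 × 10⁷ M⁻¹ h⁻¹)
    2 second chain carrier → ended chains B (k = 5.60 × 10⁷ M⁻¹ s⁻¹)
    2 first chain carrier → ended chains A (k = 4.10 × 10⁶ M⁻¹ s⁻¹)
    coupling partner → decomposition product (k = 3.80 × 10⁻⁴ h⁻¹)
    coupling partner + by-product ⇌ idle adduct, settled at all times (K = 16000 M⁻¹)
    initiator → 2 initiating radical (k = 0.0200 h⁻¹)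
    substrate + initiating radical → capped initiator + first chain carrier (k = 96000 M⁻¹ s⁻¹)

Autumn had not come to rest. Its free coupling partner stood at 0.62 % of charge. Taking the charge less the quenched reagent, with partner held in idle adduct counted as spent, its cost at 10.0 h was 1.61, near the 1.57 read from north-west. The same flask read at 25 h had reached 61.7 %, at a cost of 1.39. Between those two times, autumn's idle adduct fell from 0.00694 M to 0.00601 M. Left to 100 h, winter reached 63.1 %, autumn 77.1 % and noon 94.1 %.

The numbers in the tables were computed for an exercise; scatter was added.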